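(All runs stem from a simulated flask with constants of no real substance, noise included.)

Do not count the whole charge of free enzyme as working enzyme. 0.061 µM of impurity stands against 0.51 µM, so if each impurity takes one enzyme, reckon with 0.449 µM.

the same everywhere: free enzyme 0.51 µM; impurity 0.061 µM
- south-west: starting material 19 mM; second substrate 20.9 mM; run made earlier
- south: starting material 19 mM; second substrate 31 mM; run made earlier
- larch: starting material 19 mM; second substrate 20.9 mM (fed, over 4.00 min); a stirred flask in which second substrate is dosed at a steady rate over 4.00 min without added volume, worked up at 8.0 min; time 8.0 min
- alder: starting material 19 mM; second substrate 20.9 mM; one stirred flow tank at steady state, fed with the mixture as stated, mean residence time 8.0 min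
- ash: starting material 19 mM; second substrate 20.9 mM; everything together in a closed stirred flask, run for 8.0 min; time 8.0 min
- elm: starting material 19 mM (fed, over 4.00 min); second substrate 20.9 mM; a stirred flask in which starting material is dosed at a steady rate over 4.00 min without added volume, worked up at 8.0 min; time 8.0 min

| run | time / min | target / % |
|---|---|---|
| south-west | 1.50 | 8.8 |
| south-west | 3.00 | 17.0 |
| south-west | 5.00 | 25.8 |
| south-west | 6.00 | 29.8 |
| south-west | 8.00 | 36.8 |
| south | 0.200 | 1.5 |
| south | 0.333 | 2.5 |
| south | 0.667 | 5.2 |
| south | 1.33 | 10.0 |
| south | 2.50 | 17.2 |

(standard deviation of a reading: 0.5 percentage points)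

- the stated concentrations are those of everything mixed, before any reaction; amounts are the same in each set-up
- on the list of suspects stand: free enzyme + impurity -> spent catalyst; second complex -> free enzyme + target; starting material + free enzyme <-> first complex; first complex <-> loaded enzyme + first product; second substrate + loaded enzyme <-> second complex
- the feed brings no volume worth counting
- the earlier runs were made in a closed, stirred flask

- the set-up with the highest amount of target at the outlet or at the end, in percent of the starting material put in ("none" if the first two lie within 2 percentage points) (larch / alder / ash / elm / none)
- amount of target at the outlet or at the end, in percent of the starting material put in, larch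
- amount of target at the outlet or at the end, in percent of the starting material put in, alder
- amount of target at the outlet or at the end, in percent of the starting material put in, ash
- amount of target at the outlet or at the end, in percent of the starting material put in, elm

Start from the last south-west reading, 36.8% target at 8.00 min, which carries a scatter of 0.5 percentage points. It gives T = 12.1 min, the half-life of starting material in the closed flask at this charge, read as if the loss were first order.

Ash has the south-west charge, and 8.0 min is 0.661 of T, so expect that reading back. Take a steady feed as losing 2.00 min of running. Larch and elm then get 6.00 min, which reckons to 29.1% target. Count this as a low figure: the early rate rose 1.28-fold in the south run for 1.48-fold second substrate. For alder, the same T reckons to 31.4%. Do not dose ash or move it to the tank.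

The forecast names ash: larch 31%, alder 30%, ash 36.8%, elm 32%, on the ground that “Dosing wastes the early minutes”. Its larch and elm stand above this reckoning, and its alder below.

The flask gives ash: larch 31.0%, alder 30.0%, ash 36.7%, elm 32.6%.

    free enzyme + impurity → spent catalyst (k = 4.80 × 10⁶ M⁻¹ s⁻¹)
    second complex → free enzyme + target (k = 340 s⁻¹)
    starting material + free enzyme ⇌ first complex (K = 22.0 M⁻¹, k = 8.50 × 10⁵ M⁻¹ s⁻¹)
    first complex ⇌ loaded enzyme + first product (K = 0.0440 M, k = 470 s⁻¹)
    second substrate + loaded enzyme ⇌ second complex (K = 12.0 M⁻¹, k = 9.40 × 10⁵ M⁻¹ s⁻¹)

Ash stops at 36.7% because of the undoing of second complex into second substrate + loaded enzyme, a part of the reason, acting together with the time allowed: with that undoing taken away ash gives 75.9%, and with the time run on to 80.0 min it gives 91.5%. By T, larch's result equals 6.48 min of closed running, so on this reckoning the feed cost 1.52 min.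

Now take larch with 1.30 µM of free enzyme. Working enzyme of 1.24 µM shortens T to 4.38 min, so 6.00 min reckons to 61.3%. That neighbour flask gives 58.1%.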